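The route cuts the spiro C–CH2 bond of ring B and restores an O–C bond to the allylic CH carbon. The spiro carbon is C2 of the ring A 1,3-dione and carries a CH2–C(R)=CH allyl arm, so ring B is the Claisen product of a ring A enol ether. One thermal [3,3] shift of a cis-2-alkenyl-4-isopropyl dihydropyran, fused to ring A through the oxygen of the CMe2-flanked carbonyl, closes cyclohexene ring B, opens the pyran and sets the quaternary spiro centre by chirality transfer. The precursor is built from a dearomatised phloroglucinol dione by asymmetric Michael addition, Ni/Cr alkenylation and cyclodehydration.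

Key step: step 8

Assumption: 8 and 13 are drawn as open enol forms although both should rest largely as cyclic lactol or hemiketal tautomers, and ring closure in step 7 is taken to use the oxygen on the CMe2-flanked carbon; if the other oxygen closed instead, the antipodal ligand in step 6 would supply the epimeric carbinol, which leads to the same target.

Step 1
Reactants: 1 2,4,6-trihydroxyacetophenone
Product: 4 2-acetyl-3,5-dihydroxy-4,6,6-trimethylcyclohexa-2,4-dien-1-one, via monomethyl acetophenone 2 (not isolated), via dimethyl acetophenone 3 (not isolated)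
Conditions: NaOMe (3.3 equiv), MeI (3.1 equiv), MeOH, 0 °C to reflux; aq. HCl
Reagents that add atoms: iodomethane, CI
Why: Base-mediated dearomative C-methylation of an acylphloroglucinol is a known way to such cyclic triketones, since the phenoxide is methylated at both free ring carbons and once more at one of them while the acetyl-bearing carbon stays blocked, and the trimethyl compound is then separated from under- and over-methylated material.

Step 2
Reactants: 4 2-acetyl-3,5-dihydroxy-4,6,6-trimethylcyclohexa-2,4-dien-1-one
Product: 5 2-acetyl-3-hydroxy-5-methoxy-4,4,6-trimethylcyclohexa-2,5-dien-1-one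
Conditions: Me3SiCHN2 (1.1 equiv), toluene–MeOH 4:1, 0 °C
Reagents that add atoms: trimethylsilyldiazomethane, C[Si](C)(C)C=[N+]=[N-]
Why: O-Methylation of an acidic enol by a diazoalkane should take only the free vinylogous acid OH, because the other enol proton is held in the hydrogen-bonded chelate of the 2-acetyl-1,3-dione, which puts the methyl enol ether on the carbon between CMe2 and CMe.

Step 3
Reactants: 5 2-acetyl-3-hydroxy-5-methoxy-4,4,6-trimethylcyclohexa-2,5-dien-1-one
Product: 6 5-methoxy-4,6,6-trimethylcyclohex-4-ene-1,3-dione
Conditions: NaOMe (4 equiv), dry MeOH, 80 °C (sealed tube); cold aq. HCl to pH 4–5, rapid extraction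
Reagents that add atoms: none
Why: Retro-Claisen cleavage of a beta-triketone by alkoxide, in which methoxide should add to the exocyclic acetyl carbonyl (the ring carbonyls are shielded by CMe2 or deactivated as a vinylogous ester) and expel the stabilised dione anion, while exchange at the methyl enol ether is degenerate in methanol and the anionic state guards it against hydrolysis.

Step 4
Reactants: 6 5-methoxy-4,6,6-trimethylcyclohex-4-ene-1,3-dione; 7 (E)-4-methylpent-2-enal
Product: 8 3-hydroxy-5-methoxy-4,4,6-trimethyl-2-[(3S)-4-methyl-1-oxopentan-3-yl]cyclohexa-2,5-dien-1-one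
Conditions: (S)-2-[diphenyl(trimethylsilyloxy)methyl]pyrrolidine (10 mol %), PhCO2H (10 mol %), CH2Cl2, 0 °C to rt
Reagents that add atoms: none
Why: Iminium-catalysed enantioselective Michael addition of a cyclic 1,3-dione to an enal, in which the diphenyl(silyloxy)methyl group of the (S)-pyrrolidine shields one face of the E-iminium ion so that the dione C2 should add to the other face of the enal beta-carbon and give the S centre, the adduct being trapped as its lactol.

Step 5
Reactants: 9 6-methylhept-5-en-2-one
Product: 11 6-methylhepta-1,5-dien-2-yl trifluoromethanesulfonate, via lithium enolate 10 (not isolated)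
Conditions: LiN(iPr)2 (1.1 equiv), THF, −78 °C; PhNTf2 (1.1 equiv), −78 to 0 °C
Reagents that add atoms: N-phenylbis(trifluoromethanesulfonimide), O=S(=O)(N(c1ccccc1)S(=O)(=O)C(F)(F)F)C(F)(F)F
Why: Kinetic deprotonation of a methyl ketone by a hindered lithium amide at low temperature takes the methyl side, and O-sulfonylation of that enolate by the triflimide gives the terminal enol triflate.

Step 6
Reactants: 8 3-hydroxy-5-methoxy-4,4,6-trimethyl-2-[(3S)-4-methyl-1-oxopentan-3-yl]cyclohexa-2,5-dien-1-one; 11 6-methylhepta-1,5-dien-2-yl trifluoromethanesulfonate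
Product: 13 3-hydroxy-2-[(3S,5R)-5-hydroxy-2,10-dimethyl-6-methylideneundec-9-en-3-yl]-5-methoxy-4,4,6-trimethylcyclohexa-2,5-dien-1-one, via alkenylchromium dichloride 12 (not isolated)
Conditions: CrCl2 (4 equiv), N-[2-(4-isopropyl-4,5-dihydrooxazol-2-yl)-6-methylphenyl]methanesulfonamide (single enantiomer, 4.4 equiv), Et3N (4.4 equiv), NiCl2 (5 mol %), THF, rt; aq. ethylenediamine work-up
Reagents that add atoms: none
Why: Nozaki–Hiyama–Kishi reaction, in which the enol triflate adds oxidatively to nickel, is passed on to chromium and the alkenylchromium species adds to the aldehyde released from the lactol, the chiral oxazoline sulfonamide on chromium (the antipode that gives 5R is chosen in a first trial) being expected to override the weak bias of the remote 3S centre.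

Step 7
Reactants: 13 3-hydroxy-2-[(3S,5R)-5-hydroxy-2,10-dimethyl-6-methylideneundec-9-en-3-yl]-5-methoxy-4,4,6-trimethylcyclohexa-2,5-dien-1-one
Product: 15 (2R,4S)-7-methoxy-6,8,8-trimethyl-2-(6-methylhepta-1,5-dien-2-yl)-4-(propan-2-yl)-3,4-dihydro-2H-chromen-5(8H)-one, via cyclic hemiketal 14 (not isolated)
Conditions: pyridinium p-toluenesulfonate (10 mol %), 4 Å molecular sieves, toluene, 40 °C
Reagents that add atoms: none
Why: Acid-catalysed intramolecular enol ether formation of a delta-hydroxy 1,3-dione (cyclodehydration), in which the alcohol oxygen adds to a ring carbonyl and water leaves from the hemiketal, so the carbinol C–O bond and its R configuration are retained, reversible closure should settle on the cross-conjugated doubly vinylogous ester through the CMe2-flanked carbon, and the weak acid is chosen so that the allylic C–O bond does not ionise.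

Step 8
Reactants: 15 (2R,4S)-7-methoxy-6,8,8-trimethyl-2-(6-methylhepta-1,5-dien-2-yl)-4-(propan-2-yl)-3,4-dihydro-2H-chromen-5(8H)-one
Product: 16 (6R,11S)-3-methoxy-2,4,4-trimethyl-8-(4-methylpent-3-en-1-yl)-11-(propan-2-yl)spiro[5.5]undeca-2,8-diene-1,5-dione
Conditions: degassed o-xylene (0.02 M), 2,6-di-tert-butyl-4-methylpyridine (10 mol %), 150–170 °C, sealed base-washed tube
Reagents that add atoms: none
Why: Proposed new method: in 15 the ring A enol ether (O1–C8a=C4a) and the allylic ether (O1–C2–C(R)=CH2) make up an allyl vinyl ether locked in one ring, so heating should trigger a concerted suprafacial [3,3] shift through a boat-shaped, bicyclo[2.2.2]octene-like array that breaks O1–C2 and joins the terminal =CH2 carbon to C4a, the future spiro carbon. The closest known reaction types are the thermal Claisen rearrangement of 2-alkenyl-3,4-dihydro-2H-pyrans to cyclohex-3-enyl carbonyl compounds and the O-allyl to C-allyl rearrangement of enol ethers of 2-substituted cyclic 1,3-diones; their combination on a ring-fused vinylogous ester with formation of a spiro centre is the untested part. Ring B closes as the six-membered pericyclic array itself (C4a, the new CH2, C(R)=C2H, C3H2 and C4), the only other C–C closure being four-membered, while the pyran opens to give the second ketone of ring A. The new stereocentre, the quaternary spiro carbon, is controlled by the C2 carbinol centre, which is consumed: the alkenyl group can only reach the face of C4a on which it stands, cis to the isopropyl group, and because the ether oxygen sits on the CMe2-flanked carbon this places the isopropyl group cis to the vinylogous ester carbonyl (6R next to the untouched 11S centre). The step needs face selectivity at C4a and the concerted path to win over retro-hetero-Diels–Alder cleavage or ionisation to an allyl cation and a dione enolate; the cis tether secures the first, and the unhindered CH2 terminus, the electron-rich doubly donor-substituted enol ether carbon, the gain of a C=O and a C–C bond for one C–O bond, and acid-free heating in a non-polar solvent should secure the second.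

Compound list
1 | 2,4,6-trihydroxyacetophenone | CC(=O)c1c(O)cc(O)cc1O | starting material
2 | 2',4',6'-trihydroxy-3'-methylacetophenone (not isolated) | CC(=O)c1c(O)cc(O)c(C)c1O | intermediate
3 | 2',4',6'-trihydroxy-3',5'-dimethylacetophenone (not isolated) | CC(=O)c1c(O)c(C)c(O)c(C)c1O | intermediate
4 | 2-acetyl-3,5-dihydroxy-4,6,6-trimethylcyclohexa-2,4-dien-1-one (dienol form of 2-acetyl-4,6,6-trimethylcyclohexane-1,3,5-trione) | CC(=O)C1=C(O)C(C)=C(O)C(C)(C)C1=O | intermediate
5 | 2-acetyl-3-hydroxy-5-methoxy-4,4,6-trimethylcyclohexa-2,5-dien-1-one (enol form of 2-acetyl-5-methoxy-4,6,6-trimethylcyclohex-4-ene-1,3-dione) | COC1=C(C)C(=O)C(C(C)=O)=C(O)C1(C)C | intermediate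
6 | 5-methoxy-4,6,6-trimethylcyclohex-4-ene-1,3-dione | COC1=C(C)C(=O)CC(=O)C1(C)C | intermediate
7 | (E)-4-methylpent-2-enal | CC(C)/C=C/C=O | starting material
8 | 3-hydroxy-5-methoxy-4,4,6-trimethyl-2-[(3S)-4-methyl-1-oxopentan-3-yl]cyclohexa-2,5-dien-1-one (open enol aldehyde form of the Michael adduct, in equilibrium with its lactols) | COC1=C(C)C(=O)C([C@@H](CC=O)C(C)C)=C(O)C1(C)C | intermediate
9 | 6-methylhept-5-en-2-one | CC(=O)CCC=C(C)C | starting material
10 | lithium 6-methylhepta-1,5-dien-2-olate (not isolated) | [Li]OC(=C)CCC=C(C)C | intermediate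
11 | 6-methylhepta-1,5-dien-2-yl trifluoromethanesulfonate | C=C(OS(=O)(=O)C(F)(F)F)CCC=C(C)C | intermediate
12 | (6-methylhepta-1,5-dien-2-yl)chromium dichloride (chiral ligand on chromium not drawn; not isolated) | C=C([Cr](Cl)Cl)CCC=C(C)C | intermediate
13 | 3-hydroxy-2-[(3S,5R)-5-hydroxy-2,10-dimethyl-6-methylideneundec-9-en-3-yl]-5-methoxy-4,4,6-trimethylcyclohexa-2,5-dien-1-one (open enol form) | COC1=C(C)C(=O)C([C@@H](C[C@@H](O)C(=C)CCC=C(C)C)C(C)C)=C(O)C1(C)C | intermediate
14 | 8a-hydroxy-7-methoxy-6,8,8-trimethyl-2-(6-methylhepta-1,5-dien-2-yl)-4-(propan-2-yl)-2,3,4,4a,8,8a-hexahydro-5H-chromen-5-one (cyclic hemiketal of 13, carbinol and CH(iPr) carbons as in 13; not isolated) | COC1=C(C)C(=O)C2C(O)(O[C@@H](C(=C)CCC=C(C)C)C[C@H]2C(C)C)C1(C)C | intermediate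
15 | (2R,4S)-7-methoxy-6,8,8-trimethyl-2-(6-methylhepta-1,5-dien-2-yl)-4-(propan-2-yl)-3,4-dihydro-2H-chromen-5(8H)-one (2,4-cis) | COC1=C(C)C(=O)C2=C(O[C@@H](C(=C)CCC=C(C)C)C[C@H]2C(C)C)C1(C)C | intermediate
16 | (6R,11S)-3-methoxy-2,4,4-trimethyl-8-(4-methylpent-3-en-1-yl)-11-(propan-2-yl)spiro[5.5]undeca-2,8-diene-1,5-dione (CNP0419264.1) | COC1=C(C)C(=O)[C@]2(CC(CCC=C(C)C)=CC[C@H]2C(C)C)C(=O)C1(C)C | target

Total step count: 8. Longest linear sequence: 7 steps (steps 1, 2, 3, 4, 6, 7 and 8); step 5 is a one-step side branch.

Steps most likely to fail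

Step 8. The [3,3] shift may be slower than cycloreversion of the pyran to an alkylidene dione and myrcene, or than ionisation of the allylic C–O bond, so that the carbinol information is lost or the congested quaternary carbon does not form. The fallback uses known reactions only and closes ring B at its C(R)=CH bond instead; it sets out from 8 and 11 and returns at 16. Wittig methylenation of 8 (Ph3P=CH2 in excess, THF) should give the terminal alkene F1. Stille hydroxymethylation of 11 (Bu3SnCH2OH, Pd(PPh3)4, LiCl, dioxane) should give 6-methyl-2-methylidenehept-5-en-1-ol F2, which methyl chloroformate and pyridine convert into the methyl carbonate F3. Tsuji–Trost C-allylation of F1 with F3 (Pd(PPh3)4, THF) should give the 2,2-disubstituted dione F4 as both epimers at the new quaternary carbon. Ring-closing metathesis with the second-generation Grubbs catalyst (H2IMes)(PCy3)Cl2Ru=CHPh in CH2Cl2 should then close ring B and give 16 together with its spiro epimer F5, from which it is separated by chromatography. Control of the spiro centre is given up in this variant.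

Step 6. The acidic dione set free on opening of the lactol may protonate or bind the alkenylchromium species, and the ligand may fail to control the new carbinol centre on a substrate of this kind. The fallback sets out from 9 and 8 and returns at 15. Condensation of 9 with 2,4,6-triisopropylbenzenesulfonyl hydrazide gives the hydrazone F6, and a Shapiro reaction (n-BuLi, THF, −78 to 0 °C) turns it into the alkenyllithium F7. Addition of an excess of F7 to 8, in which the first equivalent opens the lactol to the dione enolate, should give 13 mixed with its carbinol epimer F8. The mixture is cyclodehydrated as in step 7 and the cis-pyran 15 is separated from the trans-pyran F9 by chromatography, so that reagent control is replaced by separation at the rigid pyran stage.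

Step 3. Methoxide may add too slowly to the enolised triketone anion, or ring cleavage and loss of the methyl enol ether may compete at the temperature needed. The fallback is a halogenative deacylation that sets out from 5 and returns at 6. NaH and N-chlorosuccinimide (THF, 0 °C) should chlorinate the central carbon to give the non-enolisable 2-acetyl-2-chloro triketone F10. Its acetyl group is removed by retro-Claisen methanolysis under mild conditions (K2CO3, MeOH, 0 °C) to give the 2-chloro dione F11, and zinc dust in AcOH–THF then removes the chlorine and gives 6.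

Further compounds
F1 | step 8 | 3-hydroxy-5-methoxy-4,4,6-trimethyl-2-[(3S)-2-methylhex-5-en-3-yl]cyclohexa-2,5-dien-1-one | COC1=C(C)C(=O)C([C@@H](CC=C)C(C)C)=C(O)C1(C)C
F2 | step 8 | 6-methyl-2-methylidenehept-5-en-1-ol | C=C(CO)CCC=C(C)C
F3 | step 8 | methyl (6-methyl-2-methylidenehept-5-en-1-yl) carbonate | C=C(COC(=O)OC)CCC=C(C)C
F4 | step 8 | 5-methoxy-4,6,6-trimethyl-2-(6-methyl-2-methylidenehept-5-en-1-yl)-2-[(3S)-2-methylhex-5-en-3-yl]cyclohex-4-ene-1,3-dione (both configurations at C2) | COC1=C(C)C(=O)C(CC(=C)CCC=C(C)C)([C@@H](CC=C)C(C)C)C(=O)C1(C)C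
F5 | step 8 | (6S,11S)-3-methoxy-2,4,4-trimethyl-8-(4-methylpent-3-en-1-yl)-11-(propan-2-yl)spiro[5.5]undeca-2,8-diene-1,5-dione (spiro epimer of 16) | COC1=C(C)C(=O)[C@@]2(CC(CCC=C(C)C)=CC[C@H]2C(C)C)C(=O)C1(C)C
F6 | step 6 | 6-methylhept-5-en-2-one 2,4,6-triisopropylbenzenesulfonylhydrazone | CC(CCC=C(C)C)=NNS(=O)(=O)c1c(C(C)C)cc(C(C)C)cc1C(C)C
F7 | step 6 | (6-methylhepta-1,5-dien-2-yl)lithium | [Li]C(=C)CCC=C(C)C
F8 | step 6 | 3-hydroxy-2-[(3S,5S)-5-hydroxy-2,10-dimethyl-6-methylideneundec-9-en-3-yl]-5-methoxy-4,4,6-trimethylcyclohexa-2,5-dien-1-one (carbinol epimer of 13) | COC1=C(C)C(=O)C([C@@H](C[C@H](O)C(=C)CCC=C(C)C)C(C)C)=C(O)C1(C)C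
F9 | step 6 | (2S,4S)-7-methoxy-6,8,8-trimethyl-2-(6-methylhepta-1,5-dien-2-yl)-4-(propan-2-yl)-3,4-dihydro-2H-chromen-5(8H)-one (2,4-trans epimer of 15) | COC1=C(C)C(=O)C2=C(O[C@H](C(=C)CCC=C(C)C)C[C@H]2C(C)C)C1(C)C
F10 | step 3 | 2-acetyl-2-chloro-5-methoxy-4,6,6-trimethylcyclohex-4-ene-1,3-dione | COC1=C(C)C(=O)C(Cl)(C(C)=O)C(=O)C1(C)C
F11 | step 3 | 2-chloro-5-methoxy-4,6,6-trimethylcyclohex-4-ene-1,3-dione | COC1=C(C)C(=O)C(Cl)C(=O)C1(C)C
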